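**Retrosynthetic overview**

1. Feature: the erythro C8–OH / C9–O-methacryloyl pair on adjacent carbons of the ten-membered carbocycle (C1–C10), between C7 of the lactone ring and quaternary C10 of the furanone ring. It is read as the syn-dihydroxylation product of a Z C8=C9 alkene, which would be the only isolated alkene of the oxygen-bridged bicycle.
2. Target ⇒ (desilylation, unmasking of C11=C13, C9 acylation, C8 silylation) cis-8,9-diol ⇒ OsO4 on the Z-C8=C9 macrocycle ⇒ ring-closing metathesis of the C7-vinyl / C10-vinyl seco compound.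
3. Seco compound ⇒ furanone from a γ-hydroxy ynone (C3 ketone, C2≡C1, C10–OH) ⇒ C3–C4 bond by Nozaki–Hiyama–Kishi coupling of a Z C4-iodoalkene with a C3 ynal.
4. Iodoalkene ⇐ (S)-5-(hydroxymethyl)butenolide (anti vinyl cuprate sets C7, a Mannich base at C11 carries the future C11=C13, Z-iodo-Wittig makes C4=C5). Ynal ⇐ isoprene monoxide (Pd-catalysed asymmetric etherification sets C10).
5. Ring order: lactone ring (chiral pool), furanone ring (step 14), ten-membered carbocycle (step 15). The α-methylene is kept as CH2NMe2 until step 19, so that neither Ru, OsO4 nor Et2NH meets an acrylate-type alkene.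

Key step: step 15

Remarks. Germacrane numbering is used for all intermediates: C1 ketone, C2=C3, O3 = ring oxygen on C3 and C10 ("3,10-epoxy"), C4(C15)=C5, C6 lactone OCH, C7, C8, C9, C10(C14), C11, C12 lactone C=O, C13 on C11. Compounds 23 and 26 are the precursor and product of the key step, with C11=C13 carried as C11H–CH2NMe2. A free α-methylene-γ-lactone is a competent partner for Ru alkylidenes and for OsO4, adds Et2NH, and has a base-labile doubly allylic H7. Assumption: the (R,R) ligand in step 7 is taken to deliver the (S) ether 13; if the sense is the opposite, the (S,S) ligand is used with nothing else changed. The facial preference claimed in step 16 rests on a hand-built model of the bicycle, not on a calculation.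

**Route**

Step 1
Reactants: 1 (S)-5-(hydroxymethyl)furan-2(5H)-one
Product: 2 (S)-5-{[tert-butyl(diphenyl)silyl]oxymethyl}furan-2(5H)-one
Conditions: TBDPSCl, imidazole, DMF, 0 °C to rt
Reagents that add atoms: tert-butyl(chloro)diphenylsilane, CC(C)(C)[Si](Cl)(c1ccccc1)c1ccccc1
Why: Silyl ether formation at the primary alcohol gives a bulky side chain on C6 that blocks one face of the butenolide, and C6 itself is untouched.

Step 2
Reactants: 2; 3 vinylmagnesium bromide
Product: 4 (4R,5S)-5-{[tert-butyl(diphenyl)silyl]oxymethyl}-4-ethenyloxolan-2-one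
Conditions: CH2=CHMgBr (2.2 equiv), CuI (1.1 equiv), THF/Me2S, −78 to −40 °C; aq NH4Cl
Reagents that add atoms: vinylmagnesium bromide 3, C=C[Mg]Br
Why: Conjugate addition of the cuprate (CH2=CH)2CuMgBr to the butenolide takes place anti to the silyloxymethyl group on C6, which sets C7 and the trans lactone.

Step 3
Reactants: 4; 5 N,N-dimethylmethyleneiminium iodide (Eschenmoser's salt)
Product: 6 (3R,4S,5S)-5-{[tert-butyl(diphenyl)silyl]oxymethyl}-3-[(dimethylamino)methyl]-4-ethenyloxolan-2-one
Conditions: LiN(SiMe3)2, THF, −78 °C; then 5, −78 °C to rt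
Reagents that add atoms: N,N-dimethylmethyleneiminium iodide 5, C[N+](C)=C.[I-]
Why: Mannich reaction of the lithium lactone enolate with the iminium salt installs C13 anti to the C7 vinyl group; the C11 centre is temporary and is erased in step 19.

Step 4
Reactants: 6
Product: 7 (3R,4S,5S)-3-[(dimethylamino)methyl]-4-ethenyl-5-(hydroxymethyl)oxolan-2-one
Conditions: Bu4NF, AcOH, THF, 0 °C to rt
Reagents that add atoms: none
Why: Fluoride-induced desilylation, buffered with acetic acid, frees the C5 alcohol without opening the lactone.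

Step 5
Reactants: 7
Product: 8 (2S,3S,4R)-4-[(dimethylamino)methyl]-3-ethenyl-5-oxooxolane-2-carbaldehyde
Conditions: (COCl)2, DMSO, CH2Cl2, −78 °C; Et3N, −78 to −20 °C; used crude
Reagents that add atoms: none
Why: Swern oxidation at low temperature should give the α-acyloxy aldehyde with C6 intact, and the aldehyde is carried on at once.

Step 6
Reactants: 8; 9 ethyltriphenylphosphonium iodide
Product: 10 (3R,4S,5S)-3-[(dimethylamino)methyl]-4-ethenyl-5-[(Z)-2-iodoprop-1-en-1-yl]oxolan-2-one
Conditions: 9, n-BuLi, THF, rt; I2, −78 °C; NaN(SiMe3)2, −20 °C; then 8, −78 to −20 °C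
Reagents that add atoms: ethyltriphenylphosphonium iodide 9, CC[P+](c1ccccc1)(c1ccccc1)c1ccccc1.[I-]; iodine, II
Why: Stork–Zhao iodo-olefination (Wittig reaction of the α-iodo ylide Ph3P=C(I)CH3) should give the Z 2-iodoalkene under kinetic control, which places iodine (the future C3) cis to C6 on C4=C5.

Step 7
Reactants: 11 2-methyl-2-vinyloxirane (racemic isoprene monoxide); 12 4-methoxybenzyl alcohol
Product: 13 (2S)-2-[(4-methoxyphenyl)methoxy]-2-methylbut-3-en-1-ol
Conditions: Pd2(dba)3·CHCl3 (1 mol%), (R,R)-DACH-phenyl Trost ligand (3 mol%), BEt3 (1 mol%), CH2Cl2, rt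
Reagents that add atoms: 4-methoxybenzyl alcohol 12, COc1ccc(CO)cc1
Why: Palladium-catalysed dynamic kinetic asymmetric allylic etherification (Trost): zerovalent palladium opens the vinyl epoxide to interconverting π-allyl complexes and the boron-bound alkoxide is delivered to the tertiary terminus inside the chiral pocket, which sets C10.

Step 8
Reactants: 13
Product: 14 (2S)-2-[(4-methoxyphenyl)methoxy]-2-methylbut-3-enal
Conditions: (COCl)2, DMSO, CH2Cl2, −78 °C; Et3N, −78 to 0 °C
Reagents that add atoms: none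
Why: Swern oxidation; the aldehyde has no α-hydrogen, so C10 cannot epimerise.

Step 9
Reactants: 14; 15 dimethyl (1-diazo-2-oxopropyl)phosphonate (Ohira–Bestmann reagent)
Product: 16 1-methoxy-4-({[(3S)-3-methylpent-1-en-4-yn-3-yl]oxy}methyl)benzene
Conditions: 15, K2CO3, MeOH, 0 °C to rt
Reagents that add atoms: dimethyl (1-diazo-2-oxopropyl)phosphonate 15, COP(=O)(OC)C(=[N+]=[N-])C(C)=O
Why: Ohira–Bestmann (Seyferth–Gilbert) homologation turns the aldehyde into the terminal alkyne C1≡C2 through the diazomethylphosphonate anion and a 1,2-shift of the alkylidene carbene.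

Step 10
Reactants: 16; 17 N,N-dimethylformamide
Product: 18 (4S)-4-[(4-methoxyphenyl)methoxy]-4-methylhex-5-en-2-ynal
Conditions: n-BuLi, THF, −78 °C; DMF, −78 to 0 °C; poured into aq KH2PO4
Reagents that add atoms: N,N-dimethylformamide 17, CN(C)C=O
Why: Formylation of the lithium acetylide with DMF adds C3, and the inverse buffered quench releases the ynal before dimethylamine can add to it.

Step 11
Reactants: 10; 18
Product: 19 (3R,4S,5S)-3-[(dimethylamino)methyl]-4-ethenyl-5-[(1Z,6S)-3-hydroxy-6-[(4-methoxyphenyl)methoxy]-2,6-dimethylocta-1,7-dien-4-yn-1-yl]oxolan-2-one (both C3 carbinol epimers)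
Conditions: CrCl2 (6 equiv), NiCl2 (2 mol%), DMSO, rt
Reagents that add atoms: none
Why: Nozaki–Hiyama–Kishi coupling: the alkenyl iodide is passed through nickel to divalent chromium and adds 1,2 to the aldehyde with retention of the Z geometry while lactone, amine and benzyl ether stay inert; the C3 carbinol epimers converge in step 12.

Step 12
Reactants: 19
Product: 20 (3R,4S,5S)-3-[(dimethylamino)methyl]-4-ethenyl-5-[(1Z,6S)-6-[(4-methoxyphenyl)methoxy]-2,6-dimethyl-3-oxoocta-1,7-dien-4-yn-1-yl]oxolan-2-one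
Conditions: MnO2, CH2Cl2, rt
Reagents that add atoms: none
Why: MnO2 oxidation of the doubly activated (allylic and propargylic) C3 alcohol should give the cross-conjugated ynone without touching the amine.

Step 13
Reactants: 20
Product: 21 (3R,4S,5S)-3-[(dimethylamino)methyl]-4-ethenyl-5-[(1Z,6S)-6-hydroxy-2,6-dimethyl-3-oxoocta-1,7-dien-4-yn-1-yl]oxolan-2-one
Conditions: CF3CO2H, anisole, CH2Cl2, 0 °C; aq NaHCO3
Reagents that add atoms: none
Why: Acidolysis of the 4-methoxybenzyl ether with anisole as cation trap frees the C10 hydroxyl; the protonated amine is inert and the C10–O bond should not ionise because the cation would sit next to the electron-poor ynone.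

Step 14
Reactants: 21
Product: 23 (3R,4S,5S)-3-[(dimethylamino)methyl]-4-ethenyl-5-{(Z)-2-[(5S)-5-ethenyl-5-methyl-4-oxo-4,5-dihydrofuran-2-yl]prop-1-en-1-yl}oxolan-2-one, via enaminone 22 (not isolated)
Conditions: Et2NH (1.2 equiv), EtOH, 0 °C; then AcOH/H2O, rt
Reagents that add atoms: water, O
Why: Conjugate addition of diethylamine to the ynone gives the enaminone, and acid hydrolysis unveils the C1 ketone while the C10 hydroxyl adds to C3 and water is lost (the γ-hydroxy ynone route to 3(2H)-furanones); brief amine contact at 0 °C should keep C4=C5 Z.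

Step 15
Reactants: 23
Product: 26 (4Z,8Z,6S,7S,10S,11R)-13-(dimethylamino)-3,10-epoxy-1-oxogermacra-2,4,8-trien-12,6-olide, via tosylate salt 24 (not isolated), via macrocycle tosylate salt 25 (not isolated)
Conditions: TsOH·H2O (1.05 equiv), CH2Cl2, rt, evaporate; second-generation Hoveyda–Grubbs catalyst RuCl2(H2IMes)(=CH-C6H4-2-OiPr) (15 mol% in three portions), 2,6-dichloro-1,4-benzoquinone (10 mol%), ClCH2CH2Cl, 0.5 mM, 80 °C, argon sparge; aq NaHCO3
Reagents that add atoms: none
Why: Ring-closing olefin metathesis: the Ru alkylidene forms at the unhindered C7 vinyl group, adds [2+2] across the C10 vinyl group and cycloreverts with loss of ethene, which creates C8=C9; the closest known reaction type is the second-generation-catalyst RCM that closes ten-membered carbocycles and oxygen-bridged medium rings at a disubstituted alkene. The ring closed is the ten-membered carbocycle C1–C10 (nine-membered through O3), formed by joining two terminal alkenes into an endocyclic alkene; the planar furanone, the s-cis C3–C4 bond and the Z C4=C5 alkene hold C6 about 4 Å from C10, so that C7–C8=C9 only has to bridge that gap. No stereocentre is made, and the alkene can only be Z because an E alkene does not fit into this short arc of the bridged ring. The step needs chemoselectivity for the two vinyl groups and cyclisation instead of oligomerisation: C4=C5 (trisubstituted, conjugated) and C2=C3 (vinylogous ester) do not engage Ru alkylidenes, the acrylate-type C11=C13 is absent (masked as CH2NMe2), and the amine is kept as its tosylate salt so that it cannot bind Ru. High dilution with removal of ethene favours ring closure, and the quinone intercepts Ru–H species that would isomerise the C7 vinyl group.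

Step 16
Reactants: 26
Product: 27 (4Z,6R,7R,8S,9S,10S,11R)-13-(dimethylamino)-3,10-epoxy-8,9-dihydroxy-1-oxogermacra-2,4-dien-12,6-olide
Conditions: OsO4 (5 mol%), NMO (1.5 equiv), acetone/H2O, 0 °C to rt; aq Na2SO3
Reagents that add atoms: N-methylmorpholine N-oxide, C[N+]1([O-])CCOCC1; water, O; both delivered through catalytic OsO4, O=[Os](=O)(=O)=O
Why: Upjohn syn-dihydroxylation ([3+2] addition of OsO4, reoxidised by NMO) of the only isolated alkene; in the 11-oxabicyclo[6.2.1] framework one face of C8=C9 is shielded by C1 of the two-carbon keto bridge, so osmium should add over the one-atom oxygen bridge O3, which gives the 8S,9S erythro diol.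

Step 17
Reactants: 27
Product: 28 (4Z,6R,7S,8S,9S,10S,11R)-13-(dimethylamino)-3,10-epoxy-9-hydroxy-1-oxo-8-(triethylsilyloxy)germacra-2,4-dien-12,6-olide
Conditions: TESCl (1.1 equiv), imidazole, CH2Cl2, −20 °C
Reagents that add atoms: chlorotriethylsilane, CC[Si](Cl)(CC)CC
Why: Regioselective silyl ether formation: the C8 hydroxyl next to tertiary C7 should react before the neopentyl-type C9 hydroxyl next to quaternary C10.

Step 18
Reactants: 28; 29 methacrylic anhydride
Product: 30 (4Z,6R,7S,8S,9S,10S,11R)-13-(dimethylamino)-3,10-epoxy-9-(methacryloyloxy)-1-oxo-8-(triethylsilyloxy)germacra-2,4-dien-12,6-olide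
Conditions: 29 (3 equiv), DMAP (1 equiv), Et3N, BHT (trace), CH2Cl2, rt to 40 °C
Reagents that add atoms: methacrylic anhydride 29, C=C(C)C(=O)OC(=O)C(C)=C
Why: DMAP-catalysed acyl transfer esterifies the remaining hindered C9 hydroxyl; C10 is quaternary, so the resulting β-acyloxy ketone cannot eliminate.

Step 19
Reactants: 30
Product: 32 (4Z,6R,7S,8S,9S,10S)-3,10-epoxy-9-(methacryloyloxy)-1-oxo-8-(triethylsilyloxy)germacra-2,4,11(13)-trien-12,6-olide, via methiodide 31 (not isolated)
Conditions: MeI, MeCN, rt, dark; evaporate; aq NaHCO3, EtOAc, rt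
Reagents that add atoms: none
Why: N-Methylation followed by E1cB (Hofmann-type) loss of trimethylamine from the β-ammonio lactone regenerates the C11=C13 methylene under conditions too mild to move the C9 ester or cleave the silyl ether.

Step 20
Reactants: 32
Product: 33 (4Z,6R,7R,8S,9S,10S)-3,10-epoxy-8-hydroxy-9-(methacryloyloxy)-1-oxogermacra-2,4,11(13)-trien-12,6-olide (target CNP0562373.1)
Conditions: HF·pyridine, pyridine, THF, 0 °C
Reagents that add atoms: none
Why: Acidic fluoride desilylation frees the C8 hydroxyl; avoiding basic fluoride should prevent C9-to-C8 acyl migration and conjugate addition to the two acrylate units.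

**Compound list**

1 | (S)-5-(hydroxymethyl)furan-2(5H)-one | OC[C@H]1OC(=O)C=C1 | starting material
2 | (S)-5-{[tert-butyl(diphenyl)silyl]oxymethyl}furan-2(5H)-one | CC(C)(C)[Si](OC[C@H]1OC(=O)C=C1)(c1ccccc1)c1ccccc1 | intermediate
3 | vinylmagnesium bromide | C=C[Mg]Br | starting material
4 | (4R,5S)-5-{[tert-butyl(diphenyl)silyl]oxymethyl}-4-ethenyloxolan-2-one | CC(C)(C)[Si](OC[C@H]1OC(=O)C[C@@H]1C=C)(c1ccccc1)c1ccccc1 | intermediate
5 | N,N-dimethylmethyleneiminium iodide | C[N+](C)=C.[I-] | starting material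
6 | (3R,4S,5S)-5-{[tert-butyl(diphenyl)silyl]oxymethyl}-3-[(dimethylamino)methyl]-4-ethenyloxolan-2-one | CC(C)(C)[Si](OC[C@H]1OC(=O)[C@@H](CN(C)C)[C@@H]1C=C)(c1ccccc1)c1ccccc1 | intermediate
7 | (3R,4S,5S)-3-[(dimethylamino)methyl]-4-ethenyl-5-(hydroxymethyl)oxolan-2-one | OC[C@H]1OC(=O)[C@@H](CN(C)C)[C@@H]1C=C | intermediate
8 | (2S,3S,4R)-4-[(dimethylamino)methyl]-3-ethenyl-5-oxooxolane-2-carbaldehyde | O=C[C@H]1OC(=O)[C@@H](CN(C)C)[C@@H]1C=C | intermediate
9 | ethyltriphenylphosphonium iodide | CC[P+](c1ccccc1)(c1ccccc1)c1ccccc1.[I-] | starting material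
10 | (3R,4S,5S)-3-[(dimethylamino)methyl]-4-ethenyl-5-[(Z)-2-iodoprop-1-en-1-yl]oxolan-2-one | I/C(C)=C\[C@H]1OC(=O)[C@@H](CN(C)C)[C@@H]1C=C | intermediate
11 | 2-methyl-2-vinyloxirane (racemic) | CC1(C=C)CO1 | starting material
12 | 4-methoxybenzyl alcohol | COc1ccc(CO)cc1 | starting material
13 | (2S)-2-[(4-methoxyphenyl)methoxy]-2-methylbut-3-en-1-ol | C=C[C@@](C)(CO)OCc1ccc(OC)cc1 | intermediate
14 | (2S)-2-[(4-methoxyphenyl)methoxy]-2-methylbut-3-enal | C=C[C@@](C)(C=O)OCc1ccc(OC)cc1 | intermediate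
15 | dimethyl (1-diazo-2-oxopropyl)phosphonate | COP(=O)(OC)C(=[N+]=[N-])C(C)=O | starting material
16 | 1-methoxy-4-({[(3S)-3-methylpent-1-en-4-yn-3-yl]oxy}methyl)benzene | C=C[C@@](C)(C#C)OCc1ccc(OC)cc1 | intermediate
17 | N,N-dimethylformamide | CN(C)C=O | starting material
18 | (4S)-4-[(4-methoxyphenyl)methoxy]-4-methylhex-5-en-2-ynal | C=C[C@@](C)(C#CC=O)OCc1ccc(OC)cc1 | intermediate
19 | (3R,4S,5S)-3-[(dimethylamino)methyl]-4-ethenyl-5-[(1Z,6S)-3-hydroxy-6-[(4-methoxyphenyl)methoxy]-2,6-dimethylocta-1,7-dien-4-yn-1-yl]oxolan-2-one (C3 epimers) | C=C[C@@](C)(C#CC(O)/C(C)=C\[C@H]1OC(=O)[C@@H](CN(C)C)[C@@H]1C=C)OCc1ccc(OC)cc1 | intermediate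
20 | (3R,4S,5S)-3-[(dimethylamino)methyl]-4-ethenyl-5-[(1Z,6S)-6-[(4-methoxyphenyl)methoxy]-2,6-dimethyl-3-oxoocta-1,7-dien-4-yn-1-yl]oxolan-2-one | C=C[C@@](C)(C#CC(=O)/C(C)=C\[C@H]1OC(=O)[C@@H](CN(C)C)[C@@H]1C=C)OCc1ccc(OC)cc1 | intermediate
21 | (3R,4S,5S)-3-[(dimethylamino)methyl]-4-ethenyl-5-[(1Z,6S)-6-hydroxy-2,6-dimethyl-3-oxoocta-1,7-dien-4-yn-1-yl]oxolan-2-one | C=C[C@@](C)(C#CC(=O)/C(C)=C\[C@H]1OC(=O)[C@@H](CN(C)C)[C@@H]1C=C)O | intermediate
22 | (3R,4S,5S)-5-[(1Z,4E,6S)-5-(diethylamino)-6-hydroxy-2,6-dimethyl-3-oxoocta-1,4,7-trien-1-yl]-3-[(dimethylamino)methyl]-4-ethenyloxolan-2-one | C=C[C@@](C)(/C(N(CC)CC)=C\C(=O)/C(C)=C\[C@H]1OC(=O)[C@@H](CN(C)C)[C@@H]1C=C)O | intermediate (not isolated)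
23 | (3R,4S,5S)-3-[(dimethylamino)methyl]-4-ethenyl-5-{(Z)-2-[(5S)-5-ethenyl-5-methyl-4-oxo-4,5-dihydrofuran-2-yl]prop-1-en-1-yl}oxolan-2-one (key-step precursor) | C=C[C@]1(C)OC(=CC1=O)/C(C)=C\[C@H]1OC(=O)[C@@H](CN(C)C)[C@@H]1C=C | intermediate
24 | 4-methylbenzenesulfonate salt of 23 | C=C[C@]1(C)OC(=CC1=O)/C(C)=C\[C@H]1OC(=O)[C@@H](C[NH+](C)C)[C@@H]1C=C.Cc1ccc(S(=O)(=O)[O-])cc1 | intermediate (not isolated)
25 | 4-methylbenzenesulfonate salt of 26 | C[C@]12/C=C\[C@H]3[C@H](C[NH+](C)C)C(=O)O[C@@H]3/C=C(/C)C(=CC1=O)O2.Cc1ccc(S(=O)(=O)[O-])cc1 | intermediate (not isolated)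
26 | (4Z,8Z,6S,7S,10S,11R)-13-(dimethylamino)-3,10-epoxy-1-oxogermacra-2,4,8-trien-12,6-olide (key-step product) | C[C@]12/C=C\[C@H]3[C@H](CN(C)C)C(=O)O[C@@H]3/C=C(/C)C(=CC1=O)O2 | intermediate
27 | (4Z,6R,7R,8S,9S,10S,11R)-13-(dimethylamino)-3,10-epoxy-8,9-dihydroxy-1-oxogermacra-2,4-dien-12,6-olide | O[C@H]1[C@@H](O)[C@H]2[C@H](CN(C)C)C(=O)O[C@@H]2/C=C(/C)C2=CC(=O)[C@@]1(C)O2 | intermediate
28 | (4Z,6R,7S,8S,9S,10S,11R)-13-(dimethylamino)-3,10-epoxy-9-hydroxy-1-oxo-8-(triethylsilyloxy)germacra-2,4-dien-12,6-olide | O[C@H]1[C@@H](O[Si](CC)(CC)CC)[C@H]2[C@H](CN(C)C)C(=O)O[C@@H]2/C=C(/C)C2=CC(=O)[C@@]1(C)O2 | intermediate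
29 | methacrylic anhydride | C=C(C)C(=O)OC(=O)C(C)=C | starting material
30 | (4Z,6R,7S,8S,9S,10S,11R)-13-(dimethylamino)-3,10-epoxy-9-(methacryloyloxy)-1-oxo-8-(triethylsilyloxy)germacra-2,4-dien-12,6-olide | C=C(C)C(=O)O[C@H]1[C@@H](O[Si](CC)(CC)CC)[C@H]2[C@H](CN(C)C)C(=O)O[C@@H]2/C=C(/C)C2=CC(=O)[C@@]1(C)O2 | intermediate
31 | N-methyl ammonium iodide of 30 (13-trimethylammonio compound) | C=C(C)C(=O)O[C@H]1[C@@H](O[Si](CC)(CC)CC)[C@H]2[C@H](C[N+](C)(C)C)C(=O)O[C@@H]2/C=C(/C)C2=CC(=O)[C@@]1(C)O2.[I-] | intermediate (not isolated)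
32 | (4Z,6R,7S,8S,9S,10S)-3,10-epoxy-9-(methacryloyloxy)-1-oxo-8-(triethylsilyloxy)germacra-2,4,11(13)-trien-12,6-olide | C=C(C)C(=O)O[C@H]1[C@@H](O[Si](CC)(CC)CC)[C@H]2C(=C)C(=O)O[C@@H]2/C=C(/C)C2=CC(=O)[C@@]1(C)O2 | intermediate
33 | (4Z,6R,7R,8S,9S,10S)-3,10-epoxy-8-hydroxy-9-(methacryloyloxy)-1-oxogermacra-2,4,11(13)-trien-12,6-olide | C=C(C)C(=O)O[C@H]1[C@@H](O)[C@H]2C(=C)C(=O)O[C@@H]2/C=C(/C)C2=CC(=O)[C@@]1(C)O2 | target

**Step count**

Total: 20 steps. Longest linear sequence: 16 steps (steps 1–6, then 11–20); the second branch is steps 7–10.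

**Three steps most likely to fail**

Step 15 (ring-closing metathesis). The alkylidene formed at the C7 vinyl group may react with a second molecule faster than it closes onto the neopentyl C10 vinyl group against the strain of the bridged bicycle, so that dimers and oligomers form. The fallback closes the carbocycle before the oxygen bridge exists. It sets out from ynone 20: Et2NH in EtOH at 0 °C should give the 4-methoxybenzyl-protected enaminone F1, in which the amine is trans to the C3 ketone and C3 and C10 are therefore cis on C1=C2. TsOH converts it into the tosylate salt F2, and ring-closing metathesis under the conditions of step 15 should then give the monocyclic ten-membered trienone salt F3, which carries no bridge strain at the moment of closure. CF3CO2H/anisole followed by aqueous acid removes the benzyl ether, hydrolyses the enaminone and lets the C10 hydroxyl close across the ring onto C3 with loss of water; after a NaHCO3 wash the route is rejoined at macrocycle 26.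

Step 16 (dihydroxylation). Facial selectivity may be poor: osmium adding on the face turned to the C1–C2 bridge would give the 8R,9R diol, and slow attack at C4=C5 may accompany it. The fallback delivers the two oxygens by double inversion instead of by direct syn addition. It sets out from 26: Woodward cis-hydroxylation (I2, AgOAc, AcOH; then AcOH/H2O) forms the iodonium ion on the face that osmium would take, acetate opens it from the other side, and the acetoxonium ion that displaces iodide with inversion is hydrolysed by water. Both oxygens should therefore end on the opposite face, as the 8-O-acetyl diol F4 and the 9-O-acetyl diol F5. Acidic methanolysis (HCl, MeOH, 0 °C) of either one gives diol 27, where the route is rejoined. Iodination at C2 of the furanone is the side reaction to watch in this fallback.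

Step 6 (iodo-olefination). The basic ylide may epimerise C6 of aldehyde 8, conversion may be low and the Z:E ratio may erode. The fallback builds the Z haloalkene by stereoselective cross-coupling instead of by Wittig stereocontrol. It sets out from 8: CBr4/PPh3 in CH2Cl2 at 0 °C (non-basic) gives the 1,1-dibromoalkene F6. Trans-selective mono-methylation (Me2Zn, PdCl2(DPEphos) cat., THF, 0 °C) replaces the bromine trans to C6 and leaves the Z 2-bromoalkene F7. F7 enters the Nozaki–Hiyama–Kishi coupling with ynal 18 (CrCl2, NiCl2, DMF, 50 °C) and the route is rejoined at carbinol 19.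

**Further compounds**

F1 | step 15 | (3R,4S,5S)-5-[(1Z,4E,6S)-5-(diethylamino)-6-[(4-methoxyphenyl)methoxy]-2,6-dimethyl-3-oxoocta-1,4,7-trien-1-yl]-3-[(dimethylamino)methyl]-4-ethenyloxolan-2-one | C=C[C@@](C)(/C(N(CC)CC)=C\C(=O)/C(C)=C\[C@H]1OC(=O)[C@@H](CN(C)C)[C@@H]1C=C)OCc1ccc(OC)cc1
F2 | step 15 | 4-methylbenzenesulfonate salt of F1 | C=C[C@@](C)(/C(N(CC)CC)=C\C(=O)/C(C)=C\[C@H]1OC(=O)[C@@H](C[NH+](C)C)[C@@H]1C=C)OCc1ccc(OC)cc1.Cc1ccc(S(=O)(=O)[O-])cc1
F3 | step 15 | (1E,4Z,8Z)-1-(diethylamino)-13-(dimethylammonio)-10-[(4-methoxyphenyl)methoxy]-3-oxogermacra-1,4,8-trien-12,6-olide 4-methylbenzenesulfonate | C[C@]1(OCc2ccc(OC)cc2)/C=C\[C@H]2[C@H](C[NH+](C)C)C(=O)O[C@@H]2/C=C(/C)C(=O)/C=C1/N(CC)CC.Cc1ccc(S(=O)(=O)[O-])cc1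
F4 | step 16 | 8-O-acetate of diol 27 | O[C@H]1[C@@H](OC(C)=O)[C@H]2[C@H](CN(C)C)C(=O)O[C@@H]2/C=C(/C)C2=CC(=O)[C@@]1(C)O2
F5 | step 16 | 9-O-acetate of diol 27 | CC(=O)O[C@H]1[C@@H](O)[C@H]2[C@H](CN(C)C)C(=O)O[C@@H]2/C=C(/C)C2=CC(=O)[C@@]1(C)O2
F6 | step 6 | (3R,4S,5S)-5-(2,2-dibromoethenyl)-3-[(dimethylamino)methyl]-4-ethenyloxolan-2-one | BrC(Br)=C[C@H]1OC(=O)[C@@H](CN(C)C)[C@@H]1C=C
F7 | step 6 | (3R,4S,5S)-5-[(Z)-2-bromoprop-1-en-1-yl]-3-[(dimethylamino)methyl]-4-ethenyloxolan-2-one | Br/C(C)=C\[C@H]1OC(=O)[C@@H](CN(C)C)[C@@H]1C=C
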